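## Structural features

The target 15 is built on one oxolane ring, O1–C2–C3–C4–C5, with a 4-hydroxy-3,5-dimethoxyphenyl group on C2 and on C5 and a hydroxymethyl group on C3 and on C4; the two arenes are the only other rings. The four stereocentres are contiguous and all four substituents lie on the same face (2,3-cis, 3,4-cis, 4,5-cis). A mirror plane through O1 and the midpoint of C3–C4 makes the compound meso, (2R,3R,4S,5S), so racemic intermediates suffice. The C2–O1 and C5–O1 bonds are benzylic ethers para to a free phenol: acid, strong base or heat can open them through a benzylic cation or quinone methide, which would epimerise C2 or C5 or let a neighbouring CH2OH recapture the cation in a rearranged ring. The trioxygenated arenes are also sensitive to oxidants and strong electrophiles. The real difficulty is that the all-cis array is the most crowded diastereomer, so each centre must be set kinetically and must not later sit next to a carbonyl group in a form that can relax to a trans arrangement. The key step exploits the 1,3-relationship of the two aryl carbinol carbons across O1 and the one-carbon branches on C3 and C4: O1–C5–C4 corresponds to a 1-arylpropargylic alcohol and C2–C3 to an arylidene malonate. Their union gives the oxolane with C4 as an exocyclic methylene and C3 as a geminal diester, two prochiral positions from which the cis pair of hydroxymethyl groups is developed.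

## Logic of the disconnections

15 back to 14. The two phenolic O–H bonds are exchanged for O–benzyl bonds. Free para-phenols make the C2–O1 and C5–O1 bonds labile and would quench every organometallic and hydride reagent used earlier; as ethers they are inert. The forward demand is a last step that removes two benzyl groups under neutral conditions without cleaving the ring benzylic C–O bonds.

14 back to 13. The C3 hydroxymethyl carbon is raised to the carboxyl level and joined to the oxygen of the C4 hydroxymethyl group. A second five-membered ring fused at C3–C4 can only be cis-fused, so 13 holds the C3/C4 relationship in its skeleton and has no free hydroxyl. The forward demand is a hydride reduction that opens this ring without epimerising C3.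

13 back to 11. The C3–H bond is replaced by a C3–CO2Me bond. C3 becomes a quaternary, malonate-type carbon, which is the carbon nucleophile the ring construction needs, and it cannot epimerise. The forward demand is removal of that ester without opening the oxolane, with protonation at C3 on the face dictated by the ring fusion.

11 back to 8. The lactone C(=O)–O bond, the CH2–O bond and the C4–H bond are cut, which amounts to a retro-hydration to an exocyclic C4=CH2. The C4 stereocentre disappears and the two esters on C3 become equivalent; 8 has only the two aryl-bearing centres. The forward demand is an anti-Markovnikov hydration that delivers hydrogen to C4 from the face opposite both aryls; ring closure then selects the ester on the same face by itself.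

8 back to 4 and 6. The O1–C2 and C3–C4 bonds are cut. This divides the ring into a three-atom piece (O1–C5–C4) and a two-atom piece (C2–C3) of nearly equal size, both derived from one aldehyde, and removes the ring, two skeletal bonds and the C2 stereocentre at once. The forward demand is an annulation that adds oxygen before carbon, closes 5-exo onto a terminal alkyne and gives the 2,5-cis ring.

4 back to 2 and 3. The C2=C3 double bond is cut as a carbonyl condensation. The demand is only removal of water; no alkene geometry arises because the two esters are identical.

6 back to 2 and 5. The C4–C5 bond is cut as an acetylide addition to the aldehyde. Because 15 is meso, the racemate of 6 is enough and no asymmetric alkynylation is needed.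

2 back to 1. The O–benzyl bond is cut; the forward step is a simple phenol alkylation.

## Other disconnections considered

Alternative 1: The two future hydroxymethyl carbons are first joined as an alkene, and the bonds from C3 and C4 to these carbons are then cut. Those two carbons come from acetylene A2, while C3, C4 and the two future aryl-bearing carbons come from maleic anhydride A1.

- Forward key step: the triplet-sensitised [2+2] photocycloaddition of A1 and A2 gives the cyclobutene anhydride A3 (cis-3-oxabicyclo[3.2.0]hept-6-ene-2,4-dione). From A3 the two carbonyl carbons would become aryl ketones (diketone A4), the ketones would be reduced and the diol closed to the oxolane, the cyclobutene cleaved oxidatively and reduced to the two CH2OH groups, and the phenols unmasked.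
- In favour: the C3/C4 cis relationship comes from the alkene geometry of A1 and stays locked in a four-membered ring until the last C–C operation. That is a more secure hold on this relationship than any reagent-controlled step, and here the alternative is the better plan. The mirror plane is kept from the first step, so every operation is two-directional, and the starting materials are as cheap as can be; on use of symmetry it is at least the equal of the chosen plan.
- Against: C2 and C5 are made last, from carbonyl carbons, and nothing directs the aryl groups to the concave face of the bicyclo[3.2.0] skeleton, syn to the cyclobutene. Hydride addition and a cationic ring closure would both be expected to favour the convex face, which leads to the 2,3-trans/4,5-trans diastereomer and not to 15. A4 has two enolisable hydrogens and could drift to the trans diketone. Ozonolysis next to trioxygenated arenes invites over-oxidation, and irradiating a flammable gas is the least safe operation of all the plans.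
- Comparison: the chosen plan sets C2 against C5 in the ring-forming step and the side chains against the aryls afterwards by attack on the open face. Alternative 1 inverts this order and leaves the hard relationship without a controlling element. Step economy is about equal (eight to nine operations).

Alternative 2: Both aryl–ring bonds, C2–aryl and C5–aryl, are cut. This leaves the preformed oxolane diamide A5 (cis-N,N'-di(quinolin-8-yl)tetrahydrofuran-3,4-dicarboxamide) and the aryl iodide A6.

- Forward key step: each quinolinyl amide would direct Pd(OAc)2 to the neighbouring ring CH2 (C2 or C5). The five-membered palladacycle would add A6 to reach tetravalent palladium, and C–C reductive elimination, with AgOAc taking up iodide, would give the bis-arylated diamide A7. No ring is formed.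
- In favour: cyclometalation can only occur on the face of the directing amide, so each aryl arrives cis to its amide and A7 already has the all-cis array of 15 by mechanism. This is the most direct stereocontrol of any plan and better than the chosen route, which needs three separate stereo-defining events. It is also the shortest plan on paper (about six operations), so it is better on step economy too.
- Against: the second arylation must occur on a face that already carries one aryl and two amides, with an electron-rich iodide that adds slowly. A cis-1,2-diamide can close to a cyclic imide under hot, weakly basic conditions. Most seriously, A7 has two epimerisable hydrogens at C3 and C4, each alpha to an amide carbonyl, in the most strained diastereomer, and removal of the directing groups normally needs N-activation followed by a strong nucleophile or hydride. It also consumes stoichiometric silver and excess A6.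
- Comparison: in Alternative 2 the contra-thermodynamic centres are exposed to base exactly when they are hardest to hold. In the chosen plan C3 stays quaternary until it is locked in a bicyclic lactone that cannot epimerise. The alternative wins on length and on the stereochemical argument of its key step but carries more risk after it.

Alternative 3: The O1–C5 and C2–C3 bonds are cut. This divides the ring into the aldehyde A9 (identical with 2) and the donor–acceptor cyclopropane A8 (dimethyl trans-2-(4-acetoxy-3,5-dimethoxyphenyl)-3-(acetoxymethyl)cyclopropane-1,1-dicarboxylate).

- Forward key step: Sn(OTf)2 would activate the diester, the carbonyl oxygen of A9 would displace the malonate carbon from the aryl-bearing carbon with inversion, and the malonate carbon would then close onto the oxocarbenium carbon. The product would be the 2,5-cis oxolane A10 with the acetoxymethyl group cis to both aryls. Because of the inversion, the trans cyclopropane is the one that gives the 4,5-cis ring, and it is also the isomer obtained from an (E)-alkene.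
- In favour: C4 is defined before the ring exists, from alkene geometry, and not by face selection on a formed ring. The ring and three of the four centres appear in one step. On both points it is better than the chosen plan, whose key step sets one new centre. The 2,5-cis preference has the same standing in both plans.
- Against: the donor is a trioxygenated arene, and such cyclopropanes tend to open to a zwitterion under the Lewis acid, after which the C4–C5 relationship is no longer tied to the cyclopropane geometry. The donor therefore has to be attenuated as the aryl acetate, which forces two different phenol protecting groups and an extra deprotection. The extra ring substituent slows the displacement at the neighbouring carbon. A8 needs a metal-carbene cyclopropanation of an electron-rich alkene with a diazo malonate, a more hazardous reagent than any in the chosen route.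
- Comparison: removing one ester at C3 with the right configuration is the same problem in both plans and would be solved the same way, by lactonisation onto the C4 side chain. Step economy is equal or slightly worse (about ten operations), so the gain in stereochemical convergence is paid for with a less robust key step.

Key step: step 4

Remark on the chemistry: 15 is the all-cis meso diastereomer; 6 and all later chiral intermediates are racemates, so each stereo-SMILES shows one enantiomer only to fix relative configuration.

## Route

Step 1  
Reactants: 1 syringaldehyde (4-hydroxy-3,5-dimethoxybenzaldehyde)  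
Product: 2 4-benzyloxy-3,5-dimethoxybenzaldehyde  
Conditions: BnBr, K2CO3, DMF, 60 °C  
Reagents that add atoms: benzyl bromide, BrCc1ccccc1  
Why: Williamson etherification: the phenoxide formed with K2CO3 displaces bromide from benzyl bromide (SN2), and the aldehyde is inert to carbonate base.

Step 2  
Reactants: 2 4-benzyloxy-3,5-dimethoxybenzaldehyde; 3 dimethyl malonate  
Product: 4 dimethyl 2-(4-benzyloxy-3,5-dimethoxybenzylidene)malonate  
Conditions: piperidine (cat.), AcOH (cat.), toluene, reflux, azeotropic removal of water  
Reagents that add atoms: none  
Why: Knoevenagel condensation: the amine/acid pair turns the aldehyde into an iminium ion that the malonate attacks, and azeotropic removal of water drives the elimination; with two identical esters no alkene isomers arise.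

Step 3  
Reactants: 2 4-benzyloxy-3,5-dimethoxybenzaldehyde; 5 ethynylmagnesium bromide  
Product: 6 rac-1-(4-benzyloxy-3,5-dimethoxyphenyl)prop-2-yn-1-ol  
Conditions: HC≡CMgBr, THF, 0 °C to rt; aq NH4Cl  
Reagents that add atoms: none  
Why: Grignard addition of the magnesium acetylide to the aldehyde; the carbinol centre (future C5) forms as a racemate, which is all a meso target requires, and the aryl benzyl ether is inert.

Step 4  
Reactants: 6 rac-1-(4-benzyloxy-3,5-dimethoxyphenyl)prop-2-yn-1-ol (1.3 equiv); 4 dimethyl 2-(4-benzyloxy-3,5-dimethoxybenzylidene)malonate  
Product: 8 dimethyl rel-(2R,5S)-2,5-bis(4-benzyloxy-3,5-dimethoxyphenyl)-4-methylenetetrahydrofuran-3,3-dicarboxylate (2,5-cis), via propargyl ether malonate 7 (not isolated)  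
Conditions: Zn(OTf)2 (0.2 equiv), Et3N (0.5 equiv), toluene, rt to 60 °C  
Reagents that add atoms: none  
Why: Et3N and Zn(OTf)2 turn 6 into a zinc alkoxide that adds reversibly to the β-carbon of 4 (O1–C2 bond) to give the zinc enolate of 7, whose malonate carbon then adds across the zinc-activated terminal alkyne (C3–C4 bond); protonation of the vinylzinc leaves the exocyclic methylene. The closest known reaction type is the zinc- or base-promoted oxa-Michael/Conia-ene annulation of propargylic alcohols with alkylidene malonates to 3-methylenetetrahydrofurans. The one ring closes in a 5-exo-dig mode with the enolate double bond outside the new ring (enolexo). C5 comes in with racemic 6; the new centre C2 is set relative to it because the two diastereomers of 7 interconvert by retro-addition, and the one that cyclises through an envelope with both aryl groups pseudo-equatorial, which leads to the 2,5-cis ring, should close faster. The step needs 2,5-cis selectivity, and this reversibility together with the pseudo-equatorial preference of the two aryls secures it. Once C3 is quaternary no retro-addition is possible, so the cis relationship is locked in 8. The mild amine base and non-nucleophilic triflate counter-ion should disfavour isomerisation of the propargylic alcohol and migration of the exocyclic alkene into conjugation.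

Step 5  
Reactants: 8 dimethyl rel-(2R,5S)-2,5-bis(4-benzyloxy-3,5-dimethoxyphenyl)-4-methylenetetrahydrofuran-3,3-dicarboxylate  
Product: 11 methyl 6,8-bis(4-benzyloxy-3,5-dimethoxyphenyl)-2-oxo-3,7-dioxabicyclo[3.3.0]octane-1-carboxylate (cis-fused; both aryls endo), via B-alkyl-9-borabicyclononane adduct 9 (not isolated), via hydroxy diester 10 (not isolated)  
Conditions: 9-BBN, THF, 0 to 50 °C; 30% H2O2, aq NaOAc, 0 °C to rt; then DBU (cat.), toluene, 50 °C  
Reagents that add atoms: hydrogen peroxide, OO  
Why: Hydroboration–oxidation followed by lactonisation: 9-BBN adds syn across the 1,1-disubstituted alkene from the face opposite the two cis aryl groups, boron to the terminal carbon and hydrogen to C4, so the new C4 centre carries its CH2 group cis to the aryls (substrate control). Oxidation with retention gives 10, whose hydroxyl can only close a cis-fused γ-lactone onto the ester on its own face; this differentiates the two esters and defines C3 without a protection or a mono-hydrolysis.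

Step 6  
Reactants: 11 methyl 6,8-bis(4-benzyloxy-3,5-dimethoxyphenyl)-2-oxo-3,7-dioxabicyclo[3.3.0]octane-1-carboxylate  
Product: 13 6,8-bis(4-benzyloxy-3,5-dimethoxyphenyl)-3,7-dioxabicyclo[3.3.0]octan-2-one (cis-fused; both aryls endo), via lithium lactone carboxylate 12 (not isolated)  
Conditions: LiCl, H2O (2 equiv), DMSO, 140 °C  
Reagents that add atoms: none  
Why: Krapcho dealkoxycarbonylation: chloride demethylates the angular ester by SN2 at the unhindered methyl group, 12 loses CO2 and the lactone enolate is protonated by water. Only the cis ring fusion of the bicyclo[3.3.0] system is attainable, so hydrogen enters C3 cis to H-4 and the carbonyl carbon stays cis to the aryls. Opening of the enolate by loss of O1 would be the reverse of a 5-endo-trig closure and is stereoelectronically disfavoured.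

Step 7  
Reactants: 13 6,8-bis(4-benzyloxy-3,5-dimethoxyphenyl)-3,7-dioxabicyclo[3.3.0]octan-2-one  
Product: 14 [(2R,3R,4S,5S)-2,5-bis(4-benzyloxy-3,5-dimethoxyphenyl)tetrahydrofuran-3,4-diyl]dimethanol (all-cis; meso)  
Conditions: LiAlH4, THF, 0 °C to rt; H2O, aq NaOH work-up  
Reagents that add atoms: none  
Why: Hydride reduction of a γ-lactone to the 1,4-diol; the transient aldehyde is reduced faster than it can enolise, so C3 keeps its configuration, and the benzyl ethers are inert.

Step 8  
Reactants: 14 [(2R,3R,4S,5S)-2,5-bis(4-benzyloxy-3,5-dimethoxyphenyl)tetrahydrofuran-3,4-diyl]dimethanol  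
Product: 15 [(2R,3R,4S,5S)-2,5-bis(4-hydroxy-3,5-dimethoxyphenyl)tetrahydrofuran-3,4-diyl]dimethanol (all-cis; meso; the target)  
Conditions: H2 (1 atm), 10% Pd/C, EtOAc/MeOH, rt  
Reagents that add atoms: none  
Why: Catalytic hydrogenolysis of the two aryl benzyl ethers; benzyl–O bonds to a phenol oxygen are cleaved much faster than the ring benzylic C–O bonds under neutral conditions at 1 atm, and no stereocentre is involved.

## Compound list

```
1 | syringaldehyde (4-hydroxy-3,5-dimethoxybenzaldehyde) | COc1cc(C=O)cc(OC)c1O | starting material
2 | 4-benzyloxy-3,5-dimethoxybenzaldehyde | COc1cc(C=O)cc(OC)c1OCc1ccccc1 | intermediate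
3 | dimethyl malonate | COC(=O)CC(=O)OC | starting material
4 | dimethyl 2-(4-benzyloxy-3,5-dimethoxybenzylidene)malonate | COC(=O)C(=Cc1cc(OC)c(OCc2ccccc2)c(OC)c1)C(=O)OC | intermediate
5 | ethynylmagnesium bromide | C#C[Mg]Br | starting material
6 | rac-1-(4-benzyloxy-3,5-dimethoxyphenyl)prop-2-yn-1-ol (the R enantiomer is drawn) | O[C@@H](c1cc(OC)c(OCc2ccccc2)c(OC)c1)C#C | intermediate
7 | dimethyl 2-[(S)-(4-benzyloxy-3,5-dimethoxyphenyl){[(R)-1-(4-benzyloxy-3,5-dimethoxyphenyl)prop-2-yn-1-yl]oxy}methyl]malonate, racemic, present as its zinc enolate (not isolated) | COc1cc([C@H](C(C(=O)OC)C(=O)OC)O[C@@H](c2cc(OC)c(OCc3ccccc3)c(OC)c2)C#C)cc(OC)c1OCc1ccccc1 | intermediate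
8 | dimethyl rel-(2R,5S)-2,5-bis(4-benzyloxy-3,5-dimethoxyphenyl)-4-methylenetetrahydrofuran-3,3-dicarboxylate (2,5-cis) | COc1cc([C@H]2O[C@@H](c3cc(OC)c(OCc4ccccc4)c(OC)c3)C(=C)C2(C(=O)OC)C(=O)OC)cc(OC)c1OCc1ccccc1 | intermediate
9 | dimethyl 2,4,5-cis-4-[(9-borabicyclo[3.3.1]nonan-9-yl)methyl]-2,5-bis(4-benzyloxy-3,5-dimethoxyphenyl)tetrahydrofuran-3,3-dicarboxylate (not isolated) | COc1cc([C@H]2O[C@@H](c3cc(OC)c(OCc4ccccc4)c(OC)c3)[C@@H](CB3C4CCCC3CCC4)C2(C(=O)OC)C(=O)OC)cc(OC)c1OCc1ccccc1 | intermediate
10 | dimethyl 2,4,5-cis-2,5-bis(4-benzyloxy-3,5-dimethoxyphenyl)-4-(hydroxymethyl)tetrahydrofuran-3,3-dicarboxylate (not isolated) | COc1cc([C@H]2O[C@@H](c3cc(OC)c(OCc4ccccc4)c(OC)c3)[C@@H](CO)C2(C(=O)OC)C(=O)OC)cc(OC)c1OCc1ccccc1 | intermediate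
11 | methyl 6,8-bis(4-benzyloxy-3,5-dimethoxyphenyl)-2-oxo-3,7-dioxabicyclo[3.3.0]octane-1-carboxylate, cis-fused, both aryls endo (cis to the lactone ring) | COc1cc([C@H]2O[C@@H](c3cc(OC)c(OCc4ccccc4)c(OC)c3)[C@H]3COC(=O)[C@@]23C(=O)OC)cc(OC)c1OCc1ccccc1 | intermediate
12 | lithium 6,8-bis(4-benzyloxy-3,5-dimethoxyphenyl)-2-oxo-3,7-dioxabicyclo[3.3.0]octane-1-carboxylate, same configuration as 11 (not isolated) | [Li+].COc1cc([C@H]2O[C@@H](c3cc(OC)c(OCc4ccccc4)c(OC)c3)[C@H]3COC(=O)[C@@]23C([O-])=O)cc(OC)c1OCc1ccccc1 | intermediate
13 | 6,8-bis(4-benzyloxy-3,5-dimethoxyphenyl)-3,7-dioxabicyclo[3.3.0]octan-2-one, cis-fused, both aryls endo | COc1cc([C@H]2O[C@@H](c3cc(OC)c(OCc4ccccc4)c(OC)c3)[C@H]3COC(=O)[C@@H]23)cc(OC)c1OCc1ccccc1 | intermediate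
14 | [(2R,3R,4S,5S)-2,5-bis(4-benzyloxy-3,5-dimethoxyphenyl)tetrahydrofuran-3,4-diyl]dimethanol, all-cis, meso | COc1cc([C@H]2O[C@@H](c3cc(OC)c(OCc4ccccc4)c(OC)c3)[C@@H](CO)[C@H]2CO)cc(OC)c1OCc1ccccc1 | intermediate
15 | [(2R,3R,4S,5S)-2,5-bis(4-hydroxy-3,5-dimethoxyphenyl)tetrahydrofuran-3,4-diyl]dimethanol, all-cis, meso | COc1cc([C@H]2O[C@@H](c3cc(OC)c(O)c(OC)c3)[C@@H](CO)[C@H]2CO)cc(OC)c1O | target
```

## Step count and least certain steps

Total step count: 8. Longest linear sequence: 7 steps (1 to 2, then 4 or 6, then 8, 11, 13, 14, 15).

In what follows Ar stands for 4-benzyloxy-3,5-dimethoxyphenyl.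

Risk at step 4 (key step). The addition of a hindered secondary alkoxide to a donor-substituted arylidene malonate may lie far on the side of 4 and 6, so that carbocyclisation is slow. The Lewis-acidic zinc salt could then ionise the electron-rich propargylic C–O bond of 6, or the amine could isomerise the propargylic alcohol or move the exocyclic alkene of 8 into conjugation. A closure that outruns equilibration of the diastereomers of 7 would erode the 2,5-cis preference.

The fallback sets out from 4 and 6 and returns at 8; it replaces the polar ring closure by a radical one.
- The lithium alkoxide of 6 (n-BuLi, THF, −78 °C) is added to 4 and the malonate anion is trapped cold with I2. This should give dimethyl 2-iodo-2-{Ar[(1-Ar-prop-2-yn-1-yl)oxy]methyl}malonate F1.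
- Iodine-atom-transfer cyclisation (Et3B, air, benzene, rt) lets the electrophilic malonyl radical add 5-exo-dig to the alkyne and should give dimethyl 2,5-cis-2,5-di-Ar-4-(iodomethylene)tetrahydrofuran-3,3-dicarboxylate F2.
- Radical reduction of the vinyl iodide with (Me3Si)3SiH and AIBN (toluene, 80 °C) returns 8.
- The diastereomers of F1 do not interconvert. Only the one that places both aryls pseudo-equatorial in the chair-like transition state leads to the cis ring, and the trans-ring isomer would have to be separated at F2.

Risk at step 5. Face selection in the H–B delivery rests mainly on the C5 aryl, because C3 carries an ester on both faces, and it may be incomplete. Addition of the bulky borane next to a quaternary carbon may be slow, and forcing it invites ester reduction. Lactonisation to the crowded endo,endo-diaryl bicycle may stall at 10.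

The fallback sets out from 8 and returns at 10, which is lactonised to 11 as in step 5; it avoids boranes.
- Epoxidation with mCPBA (NaHCO3, CH2Cl2) anti to the aryls should give dimethyl 5,7-cis-5,7-di-Ar-1,6-dioxaspiro[2.4]heptane-4,4-dicarboxylate F3.
- Ti(C5H5)2Cl2 with Zn dust (trivalent titanium made in the flask) and 1,4-cyclohexadiene in THF opens the epoxide homolytically to the tertiary C4 radical, which takes a hydrogen atom on the face away from the aryls and gives 10 after work-up.
- This route relies on the same facial bias as the hydroboration, so it answers slow or unclean hydroboration better than it answers poor face selection.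

Risk at step 6. At 140 °C the lactone enolate may, despite the poor orbital alignment, expel O1 and re-add, which would epimerise C2 toward the less crowded exo aryl. The wet salt medium may also hydrolyse the lactone.

The fallback sets out from 11 and returns at 13; it uses a radical decarboxylation that passes through no enolate.
- LiOH (THF/H2O) followed by acidification, which recloses the lactone, should give 6,8-di-Ar-2-oxo-3,7-dioxabicyclo[3.3.0]octane-1-carboxylic acid F4.
- DCC and 1-hydroxypyridine-2(1H)-thione (CH2Cl2, dark) convert it into the 2-thioxopyridin-1(2H)-yl ester F5.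
- Visible light with t-BuSH (Barton decarboxylation) generates the C3 radical, which can take hydrogen only on the convex face of the cis-fused bicycle, and gives 13.

Risk at step 8. Hydrogenolytic opening of the ring at the C2–O1 or C5–O1 benzylic bond may compete, especially once the para-phenol is free, and traces of acid on the catalyst could epimerise C2 or C5.

The fallback sets out from 13 and returns at 15; it debenzylates without reduction and before the hydride step.
- BCl3 with pentamethylbenzene as benzyl-cation scavenger (CH2Cl2, −78 °C) removes both benzyl groups from 13, which has no free hydroxyl to recapture a benzylic cation. This should give 6,8-bis(4-hydroxy-3,5-dimethoxyphenyl)-3,7-dioxabicyclo[3.3.0]octan-2-one F6.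
- Excess LiAlH4 (THF, 0 °C, neutral NH4Cl work-up) then reduces the lactone and gives 15 directly.

## Further compounds

```
F1 | step 4 | dimethyl 2-iodo-2-{(4-benzyloxy-3,5-dimethoxyphenyl)[(1-(4-benzyloxy-3,5-dimethoxyphenyl)prop-2-yn-1-yl)oxy]methyl}malonate, relative configuration as in 7 | COc1cc([C@H](C(I)(C(=O)OC)C(=O)OC)O[C@@H](c2cc(OC)c(OCc3ccccc3)c(OC)c2)C#C)cc(OC)c1OCc1ccccc1
F2 | step 4 | dimethyl 2,5-cis-2,5-bis(4-benzyloxy-3,5-dimethoxyphenyl)-4-(iodomethylene)tetrahydrofuran-3,3-dicarboxylate, E/Z mixture | COc1cc([C@H]2O[C@@H](c3cc(OC)c(OCc4ccccc4)c(OC)c3)C(=CI)C2(C(=O)OC)C(=O)OC)cc(OC)c1OCc1ccccc1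
F3 | step 5 | dimethyl 5,7-cis-5,7-bis(4-benzyloxy-3,5-dimethoxyphenyl)-1,6-dioxaspiro[2.4]heptane-4,4-dicarboxylate, epoxide oxygen trans to the aryls | COc1cc([C@H]2O[C@@H](c3cc(OC)c(OCc4ccccc4)c(OC)c3)[C@@]3(CO3)C2(C(=O)OC)C(=O)OC)cc(OC)c1OCc1ccccc1
F4 | step 6 | 6,8-bis(4-benzyloxy-3,5-dimethoxyphenyl)-2-oxo-3,7-dioxabicyclo[3.3.0]octane-1-carboxylic acid, cis-fused, both aryls endo | COc1cc([C@H]2O[C@@H](c3cc(OC)c(OCc4ccccc4)c(OC)c3)[C@H]3COC(=O)[C@@]23C(=O)O)cc(OC)c1OCc1ccccc1
F5 | step 6 | 2-thioxopyridin-1(2H)-yl 6,8-bis(4-benzyloxy-3,5-dimethoxyphenyl)-2-oxo-3,7-dioxabicyclo[3.3.0]octane-1-carboxylate, cis-fused, both aryls endo | COc1cc([C@H]2O[C@@H](c3cc(OC)c(OCc4ccccc4)c(OC)c3)[C@H]3COC(=O)[C@@]23C(=O)ON2C=CC=CC2=S)cc(OC)c1OCc1ccccc1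
F6 | step 8 | 6,8-bis(4-hydroxy-3,5-dimethoxyphenyl)-3,7-dioxabicyclo[3.3.0]octan-2-one, cis-fused, both aryls endo | COc1cc([C@H]2O[C@@H](c3cc(OC)c(O)c(OC)c3)[C@H]3COC(=O)[C@@H]23)cc(OC)c1O
A1 | alternative 1 | maleic anhydride | O=C1OC(=O)C=C1
A2 | alternative 1 | acetylene | C#C
A3 | alternative 1 | cis-3-oxabicyclo[3.2.0]hept-6-ene-2,4-dione | O=C1OC(=O)[C@H]2C=C[C@@H]12
A4 | alternative 1 | cis-3,4-bis(4-benzyloxy-3,5-dimethoxybenzoyl)cyclobut-1-ene | O=C(c1cc(OC)c(OCc2ccccc2)c(OC)c1)[C@H]1C=C[C@H]1C(=O)c1cc(OC)c(OCc2ccccc2)c(OC)c1
A5 | alternative 2 | cis-N,N'-di(quinolin-8-yl)tetrahydrofuran-3,4-dicarboxamide | O=C(Nc1cccc2cccnc12)[C@H]1COC[C@H]1C(=O)Nc1cccc2cccnc12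
A6 | alternative 2 | 2-benzyloxy-5-iodo-1,3-dimethoxybenzene | COc1cc(I)cc(OC)c1OCc1ccccc1
A7 | alternative 2 | all-cis-2,5-bis(4-benzyloxy-3,5-dimethoxyphenyl)-N,N'-di(quinolin-8-yl)tetrahydrofuran-3,4-dicarboxamide | COc1cc([C@H]2O[C@@H](c3cc(OC)c(OCc4ccccc4)c(OC)c3)[C@@H](C(=O)Nc3cccc4cccnc34)[C@H]2C(=O)Nc2cccc3cccnc23)cc(OC)c1OCc1ccccc1
A8 | alternative 3 | dimethyl trans-2-(4-acetoxy-3,5-dimethoxyphenyl)-3-(acetoxymethyl)cyclopropane-1,1-dicarboxylate | COC(=O)C1(C(=O)OC)[C@@H](COC(C)=O)[C@@H]1c1cc(OC)c(OC(C)=O)c(OC)c1
A9 | alternative 3 | 4-benzyloxy-3,5-dimethoxybenzaldehyde (identical with 2) | COc1cc(C=O)cc(OC)c1OCc1ccccc1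
A10 | alternative 3 | dimethyl 2,4,5-cis-4-(acetoxymethyl)-5-(4-acetoxy-3,5-dimethoxyphenyl)-2-(4-benzyloxy-3,5-dimethoxyphenyl)tetrahydrofuran-3,3-dicarboxylate | COc1cc([C@H]2O[C@@H](c3cc(OC)c(OC(C)=O)c(OC)c3)[C@@H](COC(C)=O)C2(C(=O)OC)C(=O)OC)cc(OC)c1OCc1ccccc1
```
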